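**Retrosynthetic overview**

1. Rings are lettered A to H from the 2,4,6-trihydroxyphenoxy end, and position 1 of each ring is the carbon on the oxygen that leads back toward ring A. The strategy rests on ring C: its two bridging oxygens sit on adjacent carbons, C1 (O to ring B, next to C6–H) and C2 (O to ring D, next to the C3/C4/C5 triol), which is the footprint of 3,4,5-trioxygenated benzyne.
2. Key disconnection: the C1–O and C2–O bonds of ring C are made in one flask from the A–B phenoxide (nucleophile), 3,4,5-trimethoxybenzyne and a silyl peroxide (oxygen electrophile).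
3. Other ether bonds: A–B, C2–D1, E2–F1 and F5–G1 by copper-catalysed Ullmann coupling; D4–E1 (four ortho substituents) by SNAr on an ortho-fluorobenzaldehyde, then Baeyer–Villiger oxidation; G2–H1 by Chan–Lam coupling.
4. No ring is constructed (all eight benzene rings are bought) and the target has no stereocentre. Order of joining: A+B, then C (key step); D+E and F+G+H separately; ABC+DE, then +FGH; the 21 methyl ethers are cleaved last.

Key step: step 6

Remark on the chemistry: a silyl peroxide does not survive fluoride (it is desilylated to a peroxide anion) and a bare aryl anion does not outlive the aryne, so the aryne is released without fluoride from an ortho-iodoaryl triflate by iodine–magnesium exchange, and the peroxide is added only afterwards to a persistent arylmagnesium.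

**Route**

Step 1
Reactants: 1 4-bromo-2,6-dimethoxyphenol
Product: 2 2-(benzyloxy)-5-bromo-1,3-dimethoxybenzene
Conditions: BnBr, K2CO3, DMF, 60 °C
Reagents that add atoms: benzyl bromide BrCc1ccccc1
Why: Williamson ether synthesis masks the ring B phenol so that only the ring A phenol couples in step 2 and the ring B oxygen can be freed later by hydrogenolysis.

Step 2
Reactants: 3 2,4,6-trimethoxyphenol; 2 2-(benzyloxy)-5-bromo-1,3-dimethoxybenzene
Product: 4 2-(benzyloxy)-1,3-dimethoxy-5-(2,4,6-trimethoxyphenoxy)benzene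
Conditions: CuI (10 mol %), picolinic acid (20 mol %), K3PO4, DMSO, 90 °C
Reagents that add atoms: none
Why: Ullmann-type copper-catalysed diaryl ether synthesis pairs a hindered, electron-rich phenoxide with a bromide whose carbon has two hydrogen neighbours, the combination that picolinic acid ligation of monovalent copper handles best.

Step 3
Reactants: 4 2-(benzyloxy)-1,3-dimethoxy-5-(2,4,6-trimethoxyphenoxy)benzene
Product: 5 2,6-dimethoxy-4-(2,4,6-trimethoxyphenoxy)phenol
Conditions: H2 (1 atm), Pd/C, EtOAc–MeOH, rt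
Reagents that add atoms: none
Why: Catalytic hydrogenolysis cleaves only the benzylic C–O bond, since diaryl and aryl methyl ethers are inert to it.

Step 4
Reactants: 6 3,4,5-trimethoxyphenol
Product: 7 2-iodo-3,4,5-trimethoxyphenol
Conditions: NIS, MeCN, 0 °C
Reagents that add atoms: N-iodosuccinimide O=C1CCC(=O)N1I
Why: Electrophilic aromatic iodination of an electron-rich phenol whose para position is blocked and whose two ortho positions are equivalent should give a single monoiodide with one equivalent of reagent.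

Step 5
Reactants: 7 2-iodo-3,4,5-trimethoxyphenol
Product: 8 2-iodo-3,4,5-trimethoxyphenyl trifluoromethanesulfonate
Conditions: Tf2O, pyridine, CH2Cl2, 0 °C
Reagents that add atoms: trifluoromethanesulfonic anhydride O=S(=O)(OS(=O)(=O)C(F)(F)F)C(F)(F)F
Why: O-Sulfonylation of the phenol gives the ortho-iodoaryl triflate, an aryne precursor that needs no fluoride.

Step 6
Reactants: 5 2,6-dimethoxy-4-(2,4,6-trimethoxyphenoxy)phenol; 8 2-iodo-3,4,5-trimethoxyphenyl trifluoromethanesulfonate; 9 bis(trimethylsilyl) peroxide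
Product: 15 6-[2,6-dimethoxy-4-(2,4,6-trimethoxyphenoxy)phenoxy]-2,3,4-trimethoxyphenol, via potassium phenoxide 10 (not isolated), via magnesiated triflate 11 (not isolated), via 3,4,5-trimethoxybenzyne 12 (not isolated), via arylmagnesium chloride 13 (not isolated), via trimethylsilyl ether 14 (not isolated)
Conditions: KH, 18-crown-6, THF, 0 °C; 8 + Me3SiCH2MgCl (added together, slowly), −78 °C; 9, −78 → 0 °C; K2CO3 (cat.), MeOH, rt
Reagents that add atoms: bis(trimethylsilyl) peroxide (compound 9) C[Si](C)(C)OO[Si](C)(C)C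
Why: Proposed new method: iodine–magnesium exchange on 8 gives 11, which loses triflate at −78 °C and releases aryne 12 without fluoride; the crown-separated phenoxide 10 adds to C1 of 12 (the carbon next to C6–H), and the C2 carbanion is taken up by the magnesium salt set free in the same event, giving the persistent arylmagnesium 13. Only when the aryne is spent is peroxide 9 added: 13 attacks a peroxide oxygen and displaces trimethylsilanolate (substitution at oxygen), and methanolysis of silyl ether 14 gives 15, so both ring C oxygens arrive in one flask. The closest known reaction types are the addition of magnesium thiolates and amides to arynes made by iodine–magnesium exchange, with electrophilic quench of the ortho-functionalised arylmagnesium, and the oxidation of arylmagnesium halides with bis(trimethylsilyl) peroxide; a phenoxide as the nucleophile combined with an oxygen electrophile is what is new. No ring closes and no stereocentre is formed. The step needs regiocontrol on the aryne, and the C3 methoxy group beside the triple bond provides it: its inductive pull makes the remote carbon C1 the electrophilic one and stabilises the charge at C2, where it also chelates magnesium, so the aryloxy group lands at C1 and the new hydroxyl at C2 between the aryloxy and methoxy groups. It also needs the oxidant to meet neither a silicon-seeking base nor free aryne, and the anion to meet no proton donor, which the fluoride-free release, the fully deprotonated phenol in THF and the staged addition secure.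

Step 7
Reactants: 16 2-bromo-3,4,5-trimethoxybenzaldehyde
Product: 17 2-bromo-1-(dimethoxymethyl)-3,4,5-trimethoxybenzene
Conditions: HC(OMe)3, TsOH (cat.), MeOH, 50 °C
Reagents that add atoms: trimethyl orthoformate COC(OC)OC; methanol CO
Why: Acid-catalysed acetalisation masks the aldehyde against butyllithium in the next step.

Step 8
Reactants: 17 2-bromo-1-(dimethoxymethyl)-3,4,5-trimethoxybenzene
Product: 20 2-fluoro-3,4,5-trimethoxybenzaldehyde, via aryllithium 18 (not isolated), via fluoro acetal 19 (not isolated)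
Conditions: n-BuLi, THF, −78 °C; (PhSO2)2NF, −78 °C → rt; 2 M HCl, THF, rt
Reagents that add atoms: N-fluorobenzenesulfonimide O=S(=O)(c1ccccc1)N(F)S(=O)(=O)c1ccccc1; water O
Why: Bromine–lithium exchange fixes the carbanion between the acetal and a methoxy group, electrophilic fluorination with the N–F reagent puts fluorine there, and aqueous acid hydrolyses the acetal.

Step 9
Reactants: 1 4-bromo-2,6-dimethoxyphenol; 20 2-fluoro-3,4,5-trimethoxybenzaldehyde
Product: 21 2-(4-bromo-2,6-dimethoxyphenoxy)-3,4,5-trimethoxybenzaldehyde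
Conditions: Cs2CO3, DMSO, 120 °C
Reagents that add atoms: none
Why: Nucleophilic aromatic substitution (addition–elimination) at the C–F carbon activated by the ortho formyl group lets the hindered phenoxide form the ether with four ortho substituents, and it leaves untouched the aryl bromide that copper catalysis would attack.

Step 10
Reactants: 21 2-(4-bromo-2,6-dimethoxyphenoxy)-3,4,5-trimethoxybenzaldehyde
Product: 23 2-(4-bromo-2,6-dimethoxyphenoxy)-3,4,5-trimethoxyphenol, via aryl formate 22 (not isolated)
Conditions: mCPBA, CH2Cl2, 0 °C → rt; K2CO3 (cat.), MeOH, rt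
Reagents that add atoms: 3-chloroperoxybenzoic acid OOC(=O)c1cccc(Cl)c1
Why: In the Baeyer–Villiger oxidation the electron-rich aryl group (ortho aryloxy, para methoxy) migrates in preference to hydrogen, and the formate is then methanolysed to the phenol.

Step 11
Reactants: 23 2-(4-bromo-2,6-dimethoxyphenoxy)-3,4,5-trimethoxyphenol
Product: 24 1-(benzyloxy)-2-(4-bromo-2,6-dimethoxyphenoxy)-3,4,5-trimethoxybenzene
Conditions: BnBr, K2CO3, DMF, 60 °C
Reagents that add atoms: benzyl bromide BrCc1ccccc1
Why: Williamson ether synthesis masks the E2 hydroxyl so that it cannot compete with the ring C hydroxyl in step 17.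

Step 12
Reactants: 25 2,3,4-trimethoxyphenol
Product: 26 6-bromo-2,3,4-trimethoxyphenol
Conditions: NBS, i-Pr2NH (10 mol %), CH2Cl2, 0 °C
Reagents that add atoms: N-bromosuccinimide O=C1CCC(=O)N1Br
Why: Amine-mediated ortho-bromination of a phenol sends bromine to the only free carbon ortho to the hydroxyl (C6), the para position being blocked by methoxy.

Step 13
Reactants: 26 6-bromo-2,3,4-trimethoxyphenol; 27 (3,4,5-trimethoxyphenyl)boronic acid
Product: 28 1-bromo-3,4,5-trimethoxy-2-(3,4,5-trimethoxyphenoxy)benzene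
Conditions: Cu(OAc)2 (20 mol %), pyridine, 4 Å molecular sieves, O2 (1 atm), CH2Cl2, rt
Reagents that add atoms: none
Why: Chan–Lam oxidative coupling of a phenol with an arylboronic acid on divalent copper runs at room temperature, tolerates two ortho substituents on the phenol and leaves the aryl bromide untouched.

Step 14
Reactants: 28 1-bromo-3,4,5-trimethoxy-2-(3,4,5-trimethoxyphenoxy)benzene; 29 2,3-dimethoxyphenol
Product: 30 1-(2,3-dimethoxyphenoxy)-3,4,5-trimethoxy-2-(3,4,5-trimethoxyphenoxy)benzene
Conditions: CuI (10 mol %), picolinic acid (20 mol %), K3PO4, DMSO, 100 °C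
Reagents that add atoms: none
Why: Ullmann-type copper-catalysed diaryl ether synthesis joins a phenol and a bromide that each carry only one ortho substituent.

Step 15
Reactants: 30 1-(2,3-dimethoxyphenoxy)-3,4,5-trimethoxy-2-(3,4,5-trimethoxyphenoxy)benzene
Product: 31 2-{3,4-dimethoxy-5-[3,4,5-trimethoxy-2-(3,4,5-trimethoxyphenoxy)phenoxy]phenyl}-4,4,5,5-tetramethyl-1,3,2-dioxaborolane
Conditions: [Ir(OMe)(cod)]2 (1.5 mol %), 4,4'-di-tert-butyl-2,2'-bipyridine (3 mol %), B2pin2, THF, 80 °C
Reagents that add atoms: bis(pinacolato)diboron CC1(C)OB(OC1(C)C)B1OC(C)(C)C(C)(C)O1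
Why: Iridium-catalysed C–H borylation is governed by sterics, and F1 is the only C–H in 30 with no ortho substituent.

Step 16
Reactants: 31 the ring F pinacol boronate
Product: 32 1-(5-bromo-2,3-dimethoxyphenoxy)-3,4,5-trimethoxy-2-(3,4,5-trimethoxyphenoxy)benzene
Conditions: CuBr2, MeOH–H2O (1:1), 80 °C
Reagents that add atoms: copper dibromide [Cu+2].[Br-].[Br-]
Why: Copper-mediated bromodeboronation replaces boron by bromine at the same carbon (ipso substitution), so F1 is brominated without electrophilic bromination of the other electron-rich rings.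

Step 17
Reactants: 15 the A–B–C trimer phenol; 24 1-(benzyloxy)-2-(4-bromo-2,6-dimethoxyphenoxy)-3,4,5-trimethoxybenzene
Product: 33 A-to-E pentamer, all hydroxyls methylated except E2, which is a benzyl ether
Conditions: CuI (20 mol %), picolinic acid (40 mol %), K3PO4, DMSO, 100 °C
Reagents that add atoms: none
Why: Ullmann-type copper-catalysed diaryl ether synthesis again pairs a hindered phenol (C2, between aryloxy and methoxy) with a bromide (D1) that has two hydrogen neighbours.

Step 18
Reactants: 33 the A-to-E pentamer benzyl ether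
Product: 34 A-to-E pentamer with free E2 hydroxyl
Conditions: H2 (1 atm), Pd/C, EtOAc–MeOH, rt
Reagents that add atoms: none
Why: Catalytic hydrogenolysis removes the single benzyl group; no aryl halide remains that could be reduced.

Step 19
Reactants: 34 the A-to-E pentamer phenol; 32 the F–G–H bromide
Product: 35 henicosa-O-methyl ether of the target
Conditions: CuI (20 mol %), picolinic acid (40 mol %), K3PO4, DMSO, 100 °C
Reagents that add atoms: none
Why: Ullmann-type copper-catalysed diaryl ether synthesis joins the E2 phenol (one ortho substituent) to the F1 bromide (none).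

Step 20
Reactants: 35 henicosa-O-methyl ether of the target
Product: 36 CNP0309601.0
Conditions: BBr3 (excess), CH2Cl2, −78 °C → rt; MeOH, then degassed H2O
Reagents that add atoms: none
Why: Lewis acid cleavage of aryl methyl ethers with BBr3 removes each methyl group as bromomethane, while the diaryl ether bonds, which offer bromide no sp3 carbon, survive.

**Compound list**

1 | 4-bromo-2,6-dimethoxyphenol | COc1cc(Br)cc(OC)c1O | starting material
2 | 2-(benzyloxy)-5-bromo-1,3-dimethoxybenzene | COc1cc(Br)cc(OC)c1OCc1ccccc1 | intermediate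
3 | 2,4,6-trimethoxyphenol | COc1cc(OC)c(O)c(OC)c1 | starting material
4 | 2-(benzyloxy)-1,3-dimethoxy-5-(2,4,6-trimethoxyphenoxy)benzene | COc1cc(OC)c(Oc2cc(OC)c(OCc3ccccc3)c(OC)c2)c(OC)c1 | intermediate
5 | 2,6-dimethoxy-4-(2,4,6-trimethoxyphenoxy)phenol (A–B phenol) | COc1cc(OC)c(Oc2cc(OC)c(O)c(OC)c2)c(OC)c1 | intermediate
6 | 3,4,5-trimethoxyphenol | COc1cc(O)cc(OC)c1OC | starting material
7 | 2-iodo-3,4,5-trimethoxyphenol | COc1cc(O)c(I)c(OC)c1OC | intermediate
8 | 2-iodo-3,4,5-trimethoxyphenyl trifluoromethanesulfonate | COc1cc(OS(=O)(=O)C(F)(F)F)c(I)c(OC)c1OC | intermediate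
9 | bis(trimethylsilyl) peroxide | C[Si](C)(C)OO[Si](C)(C)C | starting material
10 | potassium 2,6-dimethoxy-4-(2,4,6-trimethoxyphenoxy)phenoxide (not isolated) | COc1cc(OC)c(Oc2cc(OC)c([O-])c(OC)c2)c(OC)c1.[K+] | intermediate
11 | 2-(chloromagnesio)-3,4,5-trimethoxyphenyl trifluoromethanesulfonate (not isolated) | COc1cc(OS(=O)(=O)C(F)(F)F)c([Mg]Cl)c(OC)c1OC | intermediate
12 | 3,4,5-trimethoxybenzyne, 1,2-didehydro-3,4,5-trimethoxybenzene (not isolated) | COC1=C(OC)C(OC)=CC#C1 | intermediate
13 | {6-[2,6-dimethoxy-4-(2,4,6-trimethoxyphenoxy)phenoxy]-2,3,4-trimethoxyphenyl}magnesium chloride (not isolated) | COc1cc(OC)c(Oc2cc(OC)c(Oc3cc(OC)c(OC)c(OC)c3[Mg]Cl)c(OC)c2)c(OC)c1 | intermediate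
14 | trimethylsilyl ether of 15 (not isolated) | COc1cc(OC)c(Oc2cc(OC)c(Oc3cc(OC)c(OC)c(OC)c3O[Si](C)(C)C)c(OC)c2)c(OC)c1 | intermediate
15 | 6-[2,6-dimethoxy-4-(2,4,6-trimethoxyphenoxy)phenoxy]-2,3,4-trimethoxyphenol (A–B–C trimer, free C2 hydroxyl) | COc1cc(OC)c(Oc2cc(OC)c(Oc3cc(OC)c(OC)c(OC)c3O)c(OC)c2)c(OC)c1 | intermediate
16 | 2-bromo-3,4,5-trimethoxybenzaldehyde | COc1cc(C=O)c(Br)c(OC)c1OC | starting material
17 | 2-bromo-1-(dimethoxymethyl)-3,4,5-trimethoxybenzene | COc1cc(C(OC)OC)c(Br)c(OC)c1OC | intermediate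
18 | [6-(dimethoxymethyl)-2,3,4-trimethoxyphenyl]lithium (not isolated) | COc1cc(C(OC)OC)c([Li])c(OC)c1OC | intermediate
19 | 1-(dimethoxymethyl)-2-fluoro-3,4,5-trimethoxybenzene (not isolated) | COc1cc(C(OC)OC)c(F)c(OC)c1OC | intermediate
20 | 2-fluoro-3,4,5-trimethoxybenzaldehyde | COc1cc(C=O)c(F)c(OC)c1OC | intermediate
21 | 2-(4-bromo-2,6-dimethoxyphenoxy)-3,4,5-trimethoxybenzaldehyde | COc1cc(C=O)c(Oc2c(OC)cc(Br)cc2OC)c(OC)c1OC | intermediate
22 | 2-(4-bromo-2,6-dimethoxyphenoxy)-3,4,5-trimethoxyphenyl formate (not isolated) | COc1cc(OC=O)c(Oc2c(OC)cc(Br)cc2OC)c(OC)c1OC | intermediate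
23 | 2-(4-bromo-2,6-dimethoxyphenoxy)-3,4,5-trimethoxyphenol | COc1cc(O)c(Oc2c(OC)cc(Br)cc2OC)c(OC)c1OC | intermediate
24 | 1-(benzyloxy)-2-(4-bromo-2,6-dimethoxyphenoxy)-3,4,5-trimethoxybenzene (D–E bromide) | COc1cc(OCc2ccccc2)c(Oc2c(OC)cc(Br)cc2OC)c(OC)c1OC | intermediate
25 | 2,3,4-trimethoxyphenol | COc1ccc(O)c(OC)c1OC | starting material
26 | 6-bromo-2,3,4-trimethoxyphenol | COc1cc(Br)c(O)c(OC)c1OC | intermediate
27 | (3,4,5-trimethoxyphenyl)boronic acid | COc1cc(B(O)O)cc(OC)c1OC | starting material
28 | 1-bromo-3,4,5-trimethoxy-2-(3,4,5-trimethoxyphenoxy)benzene | COc1cc(Br)c(Oc2cc(OC)c(OC)c(OC)c2)c(OC)c1OC | intermediate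
29 | 2,3-dimethoxyphenol | COc1cccc(O)c1OC | starting material
30 | 1-(2,3-dimethoxyphenoxy)-3,4,5-trimethoxy-2-(3,4,5-trimethoxyphenoxy)benzene | COc1cccc(Oc2cc(OC)c(OC)c(OC)c2Oc2cc(OC)c(OC)c(OC)c2)c1OC | intermediate
31 | 2-{3,4-dimethoxy-5-[3,4,5-trimethoxy-2-(3,4,5-trimethoxyphenoxy)phenoxy]phenyl}-4,4,5,5-tetramethyl-1,3,2-dioxaborolane | COc1cc(B2OC(C)(C)C(C)(C)O2)cc(Oc2cc(OC)c(OC)c(OC)c2Oc2cc(OC)c(OC)c(OC)c2)c1OC | intermediate
32 | 1-(5-bromo-2,3-dimethoxyphenoxy)-3,4,5-trimethoxy-2-(3,4,5-trimethoxyphenoxy)benzene (F–G–H bromide) | COc1cc(Br)cc(Oc2cc(OC)c(OC)c(OC)c2Oc2cc(OC)c(OC)c(OC)c2)c1OC | intermediate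
33 | A-to-E pentamer, methyl ethers throughout, benzyl ether at E2 | COc1cc(OC)c(Oc2cc(OC)c(Oc3cc(OC)c(OC)c(OC)c3Oc3cc(OC)c(Oc4c(OCc5ccccc5)cc(OC)c(OC)c4OC)c(OC)c3)c(OC)c2)c(OC)c1 | intermediate
34 | A-to-E pentamer, methyl ethers throughout, free hydroxyl at E2 | COc1cc(OC)c(Oc2cc(OC)c(Oc3cc(OC)c(OC)c(OC)c3Oc3cc(OC)c(Oc4c(O)cc(OC)c(OC)c4OC)c(OC)c3)c(OC)c2)c(OC)c1 | intermediate
35 | henicosa-O-methyl ether of the target | COc1cc(OC)c(Oc2cc(OC)c(Oc3cc(OC)c(OC)c(OC)c3Oc3cc(OC)c(Oc4c(Oc5cc(OC)c(OC)c(Oc6cc(OC)c(OC)c(OC)c6Oc6cc(OC)c(OC)c(OC)c6)c5)cc(OC)c(OC)c4OC)c(OC)c3)c(OC)c2)c(OC)c1 | intermediate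
36 | CNP0309601.0 | Oc1cc(O)c(Oc2cc(O)c(Oc3cc(O)c(O)c(O)c3Oc3cc(O)c(Oc4c(Oc5cc(O)c(O)c(Oc6cc(O)c(O)c(O)c6Oc6cc(O)c(O)c(O)c6)c5)cc(O)c(O)c4O)c(O)c3)c(O)c2)c(O)c1 | target

**Step count and risks**

Total steps: 20. Longest linear sequence: 9 steps (7, 8, 9, 10, 11, 17, 18, 19, 20).

Steps most likely to fail:

Step 6 (new method). Magnesium may bind the phenoxide before it reaches the aryne, so that the aryne is lost to oligomerisation. The C2 carbanion may take iodine from unreacted 8 or a proton from the medium before magnesium captures it. The arylmagnesium may attack silicon instead of oxygen of the peroxide. The fallback uses known chemistry only and sets out from 5 and from bromophenol 26 (step 12). Compound 26 is benzylated (BnBr, K2CO3) to 2-(benzyloxy)-1-bromo-3,4,5-trimethoxybenzene F1, which already carries both ring C oxygens in the right places. Ullmann coupling of 5 with F1 (CuI, picolinic acid, K3PO4, DMSO, 110 °C) should give the benzyl ether of the A–B–C trimer F2, and hydrogenolysis (H2, Pd/C) returns to the route at 15.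

Step 9. Addition–elimination may be slow, because both the attacked carbon and the phenoxide oxygen are flanked on both sides and three methoxy groups make the fluoroarene electron-rich; long heating may degrade the aldehyde. The fallback sets out from 1. Its phenoxide displaces bromide from 3-bromo-2,6-dimethoxy-1,4-benzoquinone F3 (from commercial 2,6-dimethoxy-1,4-benzoquinone and Br2) by conjugate addition–elimination, which is little affected by ortho substituents, to give 3-(4-bromo-2,6-dimethoxyphenoxy)-2,6-dimethoxy-1,4-benzoquinone F4. Reduction with Na2S2O4 gives 3-(4-bromo-2,6-dimethoxyphenoxy)-2,6-dimethoxybenzene-1,4-diol F5. The hydroxyl with a C–H neighbour is benzylated first (one equivalent of BnBr, K2CO3) to 4-(benzyloxy)-3-(4-bromo-2,6-dimethoxyphenoxy)-2,6-dimethoxyphenol F6; this selectivity rests on sterics alone and the isomers may need separating. Methylation of the remaining hydroxyl (MeI, K2CO3) returns to the route at 24 and bypasses steps 9 to 11.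

Step 20. Cleavage of 21 methyl ethers may stop at mixtures of partial ethers, and the pyrogallol-type rings may oxidise in air during isolation. The fallback sets out from 35. The crude product of the BBr3 cleavage is not isolated as the free polyphenol but acetylated at once (Ac2O, pyridine) to the henicosaacetate of the target F7, which is stable to air, can be purified on silica and can be separated from partly methylated material for recycling. Oxygen-free transesterification (NaOMe, MeOH, argon, then acidic resin) then gives 36.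

**Further compounds**

F1 | step 6 | 2-(benzyloxy)-1-bromo-3,4,5-trimethoxybenzene | COc1cc(Br)c(OCc2ccccc2)c(OC)c1OC
F2 | step 6 | benzyl ether of 15, 2-(benzyloxy)-1-[2,6-dimethoxy-4-(2,4,6-trimethoxyphenoxy)phenoxy]-3,4,5-trimethoxybenzene | COc1cc(OC)c(Oc2cc(OC)c(Oc3cc(OC)c(OC)c(OC)c3OCc3ccccc3)c(OC)c2)c(OC)c1
F3 | step 9 | 3-bromo-2,6-dimethoxy-1,4-benzoquinone | O=C1C(OC)=C(Br)C(=O)C=C1OC
F4 | step 9 | 3-(4-bromo-2,6-dimethoxyphenoxy)-2,6-dimethoxy-1,4-benzoquinone | O=C1C(OC)=C(Oc2c(OC)cc(Br)cc2OC)C(=O)C=C1OC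
F5 | step 9 | 3-(4-bromo-2,6-dimethoxyphenoxy)-2,6-dimethoxybenzene-1,4-diol | COc1cc(O)c(Oc2c(OC)cc(Br)cc2OC)c(OC)c1O
F6 | step 9 | 4-(benzyloxy)-3-(4-bromo-2,6-dimethoxyphenoxy)-2,6-dimethoxyphenol | COc1cc(OCc2ccccc2)c(Oc2c(OC)cc(Br)cc2OC)c(OC)c1O
F7 | step 20 | henicosaacetate of the target | CC(=O)Oc1cc(OC(C)=O)c(Oc2cc(OC(C)=O)c(Oc3cc(OC(C)=O)c(OC(C)=O)c(OC(C)=O)c3Oc3cc(OC(C)=O)c(Oc4c(Oc5cc(OC(C)=O)c(OC(C)=O)c(Oc6cc(OC(C)=O)c(OC(C)=O)c(OC(C)=O)c6Oc6cc(OC(C)=O)c(OC(C)=O)c(OC(C)=O)c6)c5)cc(OC(C)=O)c(OC(C)=O)c4OC(C)=O)c(OC(C)=O)c3)c(OC(C)=O)c2)c(OC(C)=O)c1
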